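## Structural features

The target, (2S)-2,3-dihydrorobustaflavone, is a biflavonoid. A naringenin unit (flavanone: ring A, heterocyclic ring C, pendant ring B) and an apigenin unit (flavone: ring A'', pyranone ring C'', pendant ring B'') are joined by one biaryl bond from C3' of flavanone ring B to C6'' of flavone ring A''. There is one stereocentre, C2 (S), benzylic, bound to O1 and β to the C4 ketone; it has no stereogenic neighbour. The flavanone is the fragile part: C2 is lost by retro-oxa-Michael opening to the 2'-hydroxychalcone, which base and the electron-releasing 4'-oxygen para to C2 both favour. The benzylic C2–O1 bond and the flavone C2''=C3'' bond are exposed under reduction, and six phenols, two of them (O5, O5'') hydrogen-bonded to a ketone, must be carried or unveiled. The real difficulty is the C3'–C6'' bond: it has three ortho oxygens (O4', O5'', O7''), and on a preformed 5,7-dioxygenated flavone C6'' and C8'' are hard to tell apart. The key step uses the fact that C6'' lies between the oxygen-bearing C5'' and C7'', while the C4a''–C8a'' bond of the same ring is the C3=C2 double bond of a 4-pyranone (ring C''). A 2-aryl resorcinol fused to an existing alkene is the pattern a vinylketene and an aryl ynol ether give on benzannulation: the ketene carbonyl becomes C5''–OH and the alkyne supplies C6'' (aryl) and C7'' (silyloxy).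

## Logic of the disconnections

**27 ⇒ 26 ⇒ 25.** The last bonds cut are the four O–CH2Ph bonds (O5, O7, O4', O4''') and, one step earlier, the O7''–Si bond. This keeps every phenol except the chelated O5''–H masked until C2 is in place, so the 4'-phenol that assists ring opening never meets a base. The forward steps must be buffered or neutral: fluoride with acetic acid, then hydrogen over palladium.

**25 ⇒ 23.** O1–C2 is cut and a tert-butoxycarbonyl group is put back on C3. The ester turns the chalcone-type acceptor into a two-point-binding alkylidene β-keto ester that a bifunctional catalyst can hold, and the cut removes ring C and the only stereocentre. The forward step needs facial control at the benzylidene carbon and acid removal of the ester (through 24) without ring opening.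

**23 ⇒ 19 + 22.** The C2=C3 double bond is cut. This splits the molecule convergently into the complete ring B–flavone half and the ring A half. The condensation must run under buffered amine catalysis so that the free phenol of 22 does not close ring C prematurely and unselectively.

**22 ⇒ 21 ⇒ 20.** The C3–CO2 bond and two O–benzyl bonds are cut, leaving a symmetric triol in which chelation sets aside one ortho hydroxyl as the future O1. The forward acylation of 21 must end on carbon, not oxygen.

**19 ⇒ 18.** Only the two acetal C–O bonds are cut. The formyl carbon (future C2) has to be masked while organolithium reagents are used on the way to 14; mild aqueous acid suffices for the release.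

**18 ⇒ 8 + 14 (key).** Three bonds of ring A'' are cut: C5''–C6'', C7''–C8'' and C4a''–C5''. Ring A'' disappears, leaving a 4-pyranone that already carries ring B'' and a two-carbon side chain, plus an aryl ynol ether. The hindered biaryl bond becomes an aryl–alkyne bond, and the 6''/8'' question is settled by construction. The forward step needs a ketene from 8 under conditions the pyranone survives, the correct orientation of the [2+2] addition, and 6π closure onto pyranone C3.

**8 ⇒ 6 ⇒ 4 ⇒ 2 + 3 ⇒ 1.** The cuts are the C=N2 bond (diazo transfer to the methyl group of 6), the pyranone O–C bond (cyclodehydration of 4), and two C–C bonds made by Claisen-type acylations (2 with 3; 1 with ethyl acetate). Carrying the side chain as a ketal-masked acetyl group avoids the acid chloride and diazomethane. The forward steps need acylation at the terminal carbon of the dianion of 2, and pyranone closure before the ketal is lost.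

**14 ⇒ 11 ⇒ 10 ⇒ 9.** The alkyne is cut so that one carbon is the ester carbon of 11 and the other comes from dibromomethane. The O–benzyl and acetal bonds then lead back to 9. The acetal and benzyl ether must tolerate lithium amide and butyllithium at low temperature.

## Other disconnections considered

**Alternative 1:** The cut runs through flavanone ring B (C2'–C3' and C4'–C5'). Ring B would be assembled from methyl coumalate A4 and the bis(trimethylsilyl) ketene acetal A2 of the flavon-6-ylacetic acid A3.
- *Forward step:* the nucleophilic carbon of A2 should attack C6 of A4, the acetal carbon should close onto C3, and loss of CO2 and silanol should aromatise the adduct to the phenol ester A1.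
- *In favour:* like the chosen plan it never couples two arenes at the hindered position. Polarity fixes the 3',4' pattern, the 4'-phenol arrives free, and the ester sits at C1'. It needs no light and no diazo compound, and on that point it is the better plan.
- *Against:* A3 requires regioselective carbon functionalisation at C6'' of a preformed 5,7-dioxygenated flavone, so the 6''/8'' problem is moved, not solved. The reacting carbon of A2 is flanked by two benzyloxy groups. Double deprotonation of A3 must spare the flavone enone. The ester of A1 still has to be brought to the aldehyde level.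
- *Comparison:* on structure both plans build an arene instead of joining two, but the chosen plan builds the ring that carries the regiochemical ambiguity. On mechanism the pyrone cycloaddition is thermally simpler than the ketene cascade, which makes it the equal or better in operation. On step economy it is longer, because A3 needs a multistep preparation, A1 needs an oxidation-state change, and the ring C endgame is the same.

**Alternative 2:** The cut is O1–C2 of ring C with an ester added at C3. The open form is the alkylidene β-keto ester A6.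
- *Forward step:* a quinidine- or quinine-derived bifunctional thiourea (pseudo-enantiomer chosen for the configuration of A5) should deliver the one free ring A phenol to the benzylidene carbon, giving the trans keto ester A5 (2S,3R).
- *In favour:* it is catalytic, established for flavanones, sets the only stereocentre late under nearly neutral conditions, and the ester leaves under acid.
- *Against, as the leading cut:* A6 still contains the C3'–C6'' bond and the whole flavone, so the biaryl problem is left to a cross-coupling at a tri-ortho-oxygenated position. The hexa-benzyl pattern also needs alkylation of the chelated O5''.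
- *Comparison:* for C2 this alternative is the equal of the chosen plan, which adopts the same kind of closure as its endgame; the two are complementary. On structure the chosen plan adds what this one lacks, a regiodefined construction of ring A''. On step economy the alternative carries one more protecting-group operation.

**Alternative 3:** The cut is C2–C3. The precursor A8 is a ring A diazomethyl ketone whose ortho oxygen carries the whole ring B–flavone unit as an arylmethyl ether.
- *Forward step:* with Rh2(PTTL)4 (enantiomer giving the drawn configuration), a chiral carboxylate complex of divalent rhodium, the carbene carbon should insert into one enantiotopic benzylic C–H bond to give A7.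
- *In favour:* a C–C bond and the stereocentre would form in one step from an achiral ether with no activating group to remove. On paper the endgame is shorter by the condensation and the decarboxylation, and on that point it is better.
- *Against:* acceptor-only carbenes are the least selective class. Six-membered C–H insertion would compete with attack on O1 (oxonium ylide, then 1,2-benzyl shift to a benzofuran-3-one), with addition to the many electron-rich arenes, and with insertion into four other O–CH2Ph groups. Enantiocontrol for terminal diazo ketones is usually modest.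
- *Comparison:* on structure it equals alternative 2 in leaving the biaryl bond unsolved. On mechanism it is riskier than an organocatalytic oxa-Michael addition. On step economy the saving at the end is likely offset by the ether formation and the diazo installation on ring A. On hazard the two plans are equal, since both handle one diazo ketone.

Key step: step 8

**Remarks on the chemistry (assumptions and corrections)**
- The C3'–C6'' axis is assumed to rotate freely at room temperature in 27, so no axial descriptor is assigned; silylated intermediates may appear as slowly interconverting rotamers.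
- The pseudo-enantiomer of the thiourea, quinidine- or quinine-derived, is chosen so that the 2S series is formed.
- Correction of bond provenance: the aryl–alkyne bond of 14 (later C3'–C6'') is not carried over from the aryl–ester bond of 11. In the Kowalski step the aryl group shifts onto the carbon delivered by dibromomethane (future C6''), and the ester carbon ends as the silyloxy-bearing carbon (future C7''). The structure of 14 is unchanged and no cross-coupling is involved.
- Atom mapping of step 8: diazo carbon → C8'', ketone carbon → C5'', aryl-bearing alkyne carbon → C6'', silyloxy-bearing alkyne carbon → C7''. Compounds 8, 14 and 18 are mutually consistent.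
- Design changes for safety and brevity: the side chain of 8 is made from an acetyl group by diazo transfer (no diazomethane). O5'' stays unprotected because the chelated phenol is inert in later steps. The Wolff step uses visible LED light. Ring closure and decarboxylation share one flask.
- Compound 21 is also a catalogue compound; buying it would remove step 10.

## Route

Step 1
Reactants: 1 1-[4-(benzyloxy)phenyl]ethanone (4'-benzyloxyacetophenone)
Product: 2 1-[4-(benzyloxy)phenyl]butane-1,3-dione
Conditions: NaH, EtOAc, THF, 0 °C → reflux; aq. HCl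
Reagents that add atoms: ethyl acetate, CCOC(C)=O
Why: Crossed Claisen condensation; the ketone enolate is acylated by ethyl acetate and deprotonation of the β-diketone drives the equilibrium; the aryl benzyl ether is inert to NaH.

Step 2
Reactants: 2 1-[4-(benzyloxy)phenyl]butane-1,3-dione; 3 methyl 2,2-dimethoxypropanoate
Product: 4 1-[4-(benzyloxy)phenyl]-6,6-dimethoxyheptane-1,3,5-trione
Conditions: LiN(iPr)2 (3.1 equiv), THF, −78 → 0 °C; then 3, −78 → 25 °C; aq. NH4Cl
Reagents that add atoms: none
Why: Claisen-type γ-acylation of a β-diketone dianion; the terminal carbanion, formed last and most reactive, attacks the non-enolisable, α,α-dialkoxy-activated ester, and the third equivalent of amide absorbs the acidity of the triketone.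

Step 3
Reactants: 4 1-[4-(benzyloxy)phenyl]-6,6-dimethoxyheptane-1,3,5-trione
Product: 6 2-acetyl-6-[4-(benzyloxy)phenyl]-4H-pyran-4-one, via ketal pyranone 5 (not isolated)
Conditions: CF3CO2H, CH2Cl2, 0 → 25 °C; then H2O, 40 °C
Reagents that add atoms: water, O
Why: Acid-catalysed cyclodehydration of a 1,3,5-triketone to the 4-pyranone, then ketal hydrolysis; a ketal next to a carbonyl ionises slowly, so ring closure to 5 should come first and the furanone closure open to a free 1,2-diketone is avoided.

Step 4
Reactants: 6 2-acetyl-6-[4-(benzyloxy)phenyl]-4H-pyran-4-one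
Product: 8 1-{6-[4-(benzyloxy)phenyl]-4-oxo-4H-pyran-2-yl}-2-diazoethanone, via trifluoroacetyl diketone 7 (not isolated)
Conditions: LiN(SiMe3)2, THF, −78 °C; CF3CO2CH2CF3; then 4-AcNHC6H4SO2N3, Et3N, H2O (1 equiv), MeCN, 25 °C
Reagents that add atoms: 4-acetamidobenzenesulfonyl azide, CC(=O)Nc1ccc(cc1)S(=O)(=O)N=[N+]=[N-]
Why: Detrifluoroacetylative (Regitz-type deacylative) diazo transfer; the kinetic methyl enolate is trifluoroacetylated, and diketone 7 takes the diazo group from the sulfonyl azide while the trifluoroacetyl group leaves on the sulfonamide nitrogen; the method is made for base-sensitive enones and needs no diazomethane.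

Step 5
Reactants: 9 methyl 5-formyl-2-hydroxybenzoate
Product: 10 methyl 2-(benzyloxy)-5-formylbenzoate
Conditions: BnBr, K2CO3, DMF, 50 °C
Reagents that add atoms: benzyl bromide, BrCc1ccccc1
Why: Williamson ether synthesis on the acidic salicylate phenol; aldehyde and ester are untouched by carbonate.

Step 6
Reactants: 10 methyl 2-(benzyloxy)-5-formylbenzoate
Product: 11 methyl 2-(benzyloxy)-5-(1,3-dioxolan-2-yl)benzoate
Conditions: HOCH2CH2OH, p-TsOH (cat.), toluene, reflux, Dean–Stark
Reagents that add atoms: ethane-1,2-diol, OCCO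
Why: Acid-catalysed acetalisation with azeotropic removal of water; the aldehyde is masked against the organolithium reagents of step 7.

Step 7
Reactants: 11 methyl 2-(benzyloxy)-5-(1,3-dioxolan-2-yl)benzoate
Product: 14 ({[2-(benzyloxy)-5-(1,3-dioxolan-2-yl)phenyl]ethynyl}oxy)triisopropylsilane, via dibromoketone enolate 12 (not isolated), via lithium ynolate 13 (not isolated)
Conditions: CH2Br2, lithium 2,2,6,6-tetramethylpiperidide, THF, −78 °C; then n-BuLi, −78 → 0 °C; then iPr3SiCl, −78 → 25 °C
Reagents that add atoms: dibromomethane, BrCBr; chlorotriisopropylsilane, CC(C)[Si](Cl)(C(C)C)C(C)C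
Why: Kowalski ester homologation stopped at the ynolate; LiCHBr2 adds to the ester, enolate 12 undergoes bromine–lithium exchange and a carbenoid 1,2-aryl shift to ynolate 13, and the bulky chlorosilane silylates oxygen; the low temperature protects the acetal C–H and the benzylic CH2.

Step 8
Reactants: 8 1-{6-[4-(benzyloxy)phenyl]-4-oxo-4H-pyran-2-yl}-2-diazoethanone; 14 ({[2-(benzyloxy)-5-(1,3-dioxolan-2-yl)phenyl]ethynyl}oxy)triisopropylsilane
Product: 18 6-[2-(benzyloxy)-5-(1,3-dioxolan-2-yl)phenyl]-2-[4-(benzyloxy)phenyl]-5-hydroxy-7-[(triisopropylsilyl)oxy]-4H-chromen-4-one, via pyranonylketene 15 (not isolated), via cyclobutenone 16 (not isolated), via dienylketene 17 (not isolated)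
Conditions: 14 (1.5 equiv), LED 440 nm, ClCH2CH2Cl (degassed, flow or batch), 25 °C; then 80 °C
Reagents that add atoms: none
Why: Danheiser benzannulation in its diazo ketone form. Light near 440 nm excites only the diazo n–π* band, so 8 loses N2 and the pyranonyl group shifts to the carbene carbon (Wolff rearrangement) to give ketene 15, while the pyranone and flavone chromophores, which absorb in the ultraviolet, are left alone. The aryl-bearing carbon of 14, the nucleophilic end of the ynol ether, attacks the ketene carbonyl carbon, and the [2+2] addition closes cyclobutenone 16, forming C5''–C6'' and C7''–C8''. At 80 °C the four-membered ring opens by reversible conrotatory 4π electrocyclic cleavage to dienylketene 17; the isomer with the pyranone cis to the ketene is drained by disrotatory 6π electrocyclisation between the ketene carbon and pyranone C3 (C4a''–C5''), which closes flavone ring A, and tautomerisation gives the chelated 5''-phenol. No stereocentre results, because the sp3 carbon of 16 is lost on ring opening. Regiochemistry rests on two substrate features: the oxygen polarisation of the alkyne places the aryl carbon next to the ketene-derived C5'' and so between the two oxygens, and C3 is the only ring carbon beside the ketene-bearing C2, so only the 6''-aryl flavone can form. The closest known cases are benzannulations of heteroaryl and alkenyl diazomethyl ketones with triisopropylsiloxyalkynes. Excess alkyne, a chelated and hindered product phenol, and a ceiling of 80 °C are meant to outrun ketene dimerisation, O-acylation of 18 and the 1,3-silyl shift of 14.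

Step 9
Reactants: 18 6-[2-(benzyloxy)-5-(1,3-dioxolan-2-yl)phenyl]-2-[4-(benzyloxy)phenyl]-5-hydroxy-7-[(triisopropylsilyl)oxy]-4H-chromen-4-one
Product: 19 4-(benzyloxy)-3-{2-[4-(benzyloxy)phenyl]-5-hydroxy-4-oxo-7-[(triisopropylsilyl)oxy]-4H-chromen-6-yl}benzaldehyde
Conditions: pyridinium p-toluenesulfonate, acetone/H2O, 50 °C
Reagents that add atoms: water, O
Why: Mild acid hydrolysis of an aryl aldehyde acetal; the aryl silyl ether and the benzyl ethers are stable to this acid.

Step 10
Reactants: 20 1-(2,4,6-trihydroxyphenyl)ethanone (2',4',6'-trihydroxyacetophenone)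
Product: 21 1-[2,4-bis(benzyloxy)-6-hydroxyphenyl]ethanone
Conditions: BnBr (2.1 equiv), K2CO3, acetone, reflux
Reagents that add atoms: benzyl bromide, BrCc1ccccc1
Why: Williamson etherification; the para hydroxyl and one ortho hydroxyl are alkylated, while the remaining ortho hydroxyl is hydrogen-bonded to the ketone and resists alkylation.

Step 11
Reactants: 21 1-[2,4-bis(benzyloxy)-6-hydroxyphenyl]ethanone
Product: 22 tert-butyl 3-[2,4-bis(benzyloxy)-6-hydroxyphenyl]-3-oxopropanoate
Conditions: LiN(SiMe3)2 (3.3 equiv), THF, −78 °C; (t-BuOCO)2O, −78 → 0 °C; aq. NH4Cl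
Reagents that add atoms: di-tert-butyl dicarbonate, CC(C)(C)OC(=O)OC(=O)OC(C)(C)C
Why: Claisen-type C-carboxylation of the lithium phenoxide–enolate dianion; any aryl carbonate formed first should pass the group to the enolate carbon by a Baker–Venkataraman-type shift, and the extra base holds the product as its enolate.

Step 12
Reactants: 19 4-(benzyloxy)-3-{2-[4-(benzyloxy)phenyl]-5-hydroxy-4-oxo-7-[(triisopropylsilyl)oxy]-4H-chromen-6-yl}benzaldehyde; 22 tert-butyl 3-[2,4-bis(benzyloxy)-6-hydroxyphenyl]-3-oxopropanoate
Product: 23 tert-butyl 2-[2,4-bis(benzyloxy)-6-hydroxybenzoyl]-3-(4-(benzyloxy)-3-{2-[4-(benzyloxy)phenyl]-5-hydroxy-4-oxo-7-[(triisopropylsilyl)oxy]-4H-chromen-6-yl}phenyl)prop-2-enoate (alkene geometry not controlled)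
Conditions: piperidine (cat.), AcOH (cat.), toluene, 4 Å molecular sieves, 25 °C
Reagents that add atoms: none
Why: Knoevenagel condensation of an aryl aldehyde with an aroylacetate under buffered amine catalysis; the ketone-chelated phenol of 22 and the absence of free base should keep uncatalysed ring closure slow, and the chelated 5''-OH does not interfere.

Step 13
Reactants: 23 tert-butyl 2-[2,4-bis(benzyloxy)-6-hydroxybenzoyl]-3-(4-(benzyloxy)-3-{2-[4-(benzyloxy)phenyl]-5-hydroxy-4-oxo-7-[(triisopropylsilyl)oxy]-4H-chromen-6-yl}phenyl)prop-2-enoate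
Product: 25 (2S)-5,7-bis(benzyloxy)-2-(4-(benzyloxy)-3-{2-[4-(benzyloxy)phenyl]-5-hydroxy-4-oxo-7-[(triisopropylsilyl)oxy]-4H-chromen-6-yl}phenyl)-2,3-dihydro-4H-chromen-4-one, via trans keto ester 24 (not isolated)
Conditions: N-[3,5-bis(trifluoromethyl)phenyl]-N'-(9-deoxy-epi-quinidin-9-yl or 9-deoxy-epi-quinin-9-yl)thiourea (10 mol %, pseudo-enantiomer that gives 24), toluene, −25 °C; then p-TsOH·H2O, 80 °C
Reagents that add atoms: none
Why: Intramolecular oxa-Michael addition (6-endo-trig) under bifunctional thiourea–tertiary amine catalysis; the thiourea binds the β-keto ester and the quinuclidine delivers the phenol to one face of the benzylidene carbon, setting C2 as S by catalyst control. C3 settles trans in 24 and is erased when acid removes the tert-butyl ester as isobutene and CO2 without base.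

Step 14
Reactants: 25 (2S)-5,7-bis(benzyloxy)-2-(4-(benzyloxy)-3-{2-[4-(benzyloxy)phenyl]-5-hydroxy-4-oxo-7-[(triisopropylsilyl)oxy]-4H-chromen-6-yl}phenyl)-2,3-dihydro-4H-chromen-4-one
Product: 26 (2S)-5,7-bis(benzyloxy)-2-(4-(benzyloxy)-3-{2-[4-(benzyloxy)phenyl]-5,7-dihydroxy-4-oxo-4H-chromen-6-yl}phenyl)-2,3-dihydro-4H-chromen-4-one
Conditions: Bu4NF, AcOH (1:1), THF, 0 °C
Reagents that add atoms: none
Why: Fluoride cleavage of an aryl silyl ether; acetic acid buffers the phenoxide so that no base-induced retro-oxa-Michael racemisation of C2 can start, and the flavanone phenols are still benzylated.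

Step 15
Reactants: 26 (2S)-5,7-bis(benzyloxy)-2-(4-(benzyloxy)-3-{2-[4-(benzyloxy)phenyl]-5,7-dihydroxy-4-oxo-4H-chromen-6-yl}phenyl)-2,3-dihydro-4H-chromen-4-one
Product: 27 (2S)-2-{3-[5,7-dihydroxy-2-(4-hydroxyphenyl)-4-oxo-4H-chromen-6-yl]-4-hydroxyphenyl}-5,7-dihydroxy-2,3-dihydro-4H-chromen-4-one
Conditions: H2 (1 atm), Pd/C (10 wt %), EtOAc/MeOH, 25 °C
Reagents that add atoms: none
Why: Hydrogenolysis of four aryl benzyl ethers under neutral conditions; O-benzyl cleavage should be faster than reduction of the flavone C2''=C3'' bond or of the cyclic benzylic C2–O1 bond, so the reaction is stopped at the calculated uptake and C2 is untouched.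

## Compound list

1 | 1-[4-(benzyloxy)phenyl]ethanone | CC(=O)c1ccc(OCc2ccccc2)cc1 | starting material
2 | 1-[4-(benzyloxy)phenyl]butane-1,3-dione | CC(=O)CC(=O)c1ccc(OCc2ccccc2)cc1 | intermediate
3 | methyl 2,2-dimethoxypropanoate | COC(=O)C(C)(OC)OC | starting material
4 | 1-[4-(benzyloxy)phenyl]-6,6-dimethoxyheptane-1,3,5-trione | CC(OC)(OC)C(=O)CC(=O)CC(=O)c1ccc(OCc2ccccc2)cc1 | intermediate
5 | 6-[4-(benzyloxy)phenyl]-2-(1,1-dimethoxyethyl)-4H-pyran-4-one | CC(OC)(OC)c1cc(=O)cc(-c2ccc(OCc3ccccc3)cc2)o1 | intermediate (not isolated)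
6 | 2-acetyl-6-[4-(benzyloxy)phenyl]-4H-pyran-4-one | CC(=O)c1cc(=O)cc(-c2ccc(OCc3ccccc3)cc2)o1 | intermediate
7 | 1-{6-[4-(benzyloxy)phenyl]-4-oxo-4H-pyran-2-yl}-4,4,4-trifluorobutane-1,3-dione | O=C(CC(=O)C(F)(F)F)c1cc(=O)cc(-c2ccc(OCc3ccccc3)cc2)o1 | intermediate (not isolated)
8 | 1-{6-[4-(benzyloxy)phenyl]-4-oxo-4H-pyran-2-yl}-2-diazoethanone | [N-]=[N+]=CC(=O)c1cc(=O)cc(-c2ccc(OCc3ccccc3)cc2)o1 | intermediate
9 | methyl 5-formyl-2-hydroxybenzoate | COC(=O)c1cc(C=O)ccc1O | starting material
10 | methyl 2-(benzyloxy)-5-formylbenzoate | COC(=O)c1cc(C=O)ccc1OCc1ccccc1 | intermediate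
11 | methyl 2-(benzyloxy)-5-(1,3-dioxolan-2-yl)benzoate | COC(=O)c1cc(C2OCCO2)ccc1OCc1ccccc1 | intermediate
12 | lithium 1-[2-(benzyloxy)-5-(1,3-dioxolan-2-yl)phenyl]-2,2-dibromoethen-1-olate | [Li+].[O-]C(=C(Br)Br)c1cc(C2OCCO2)ccc1OCc1ccccc1 | intermediate (not isolated)
13 | lithium 2-[2-(benzyloxy)-5-(1,3-dioxolan-2-yl)phenyl]ethyn-1-olate | [Li+].[O-]C#Cc1cc(C2OCCO2)ccc1OCc1ccccc1 | intermediate (not isolated)
14 | ({[2-(benzyloxy)-5-(1,3-dioxolan-2-yl)phenyl]ethynyl}oxy)triisopropylsilane | CC(C)[Si](OC#Cc1cc(C2OCCO2)ccc1OCc1ccccc1)(C(C)C)C(C)C | intermediate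
15 | 2-{6-[4-(benzyloxy)phenyl]-4-oxo-4H-pyran-2-yl}ethen-1-one (ketene) | O=C=Cc1cc(=O)cc(-c2ccc(OCc3ccccc3)cc2)o1 | intermediate (not isolated)
16 | 2-[2-(benzyloxy)-5-(1,3-dioxolan-2-yl)phenyl]-4-{6-[4-(benzyloxy)phenyl]-4-oxo-4H-pyran-2-yl}-3-[(triisopropylsilyl)oxy]cyclobut-2-en-1-one (racemic at C4) | O=C1C(c2cc(=O)cc(-c3ccc(OCc4ccccc4)cc3)o2)C(O[Si](C(C)C)(C(C)C)C(C)C)=C1c1cc(C2OCCO2)ccc1OCc1ccccc1 | intermediate (not isolated)
17 | (3E)-2-[2-(benzyloxy)-5-(1,3-dioxolan-2-yl)phenyl]-4-{6-[4-(benzyloxy)phenyl]-4-oxo-4H-pyran-2-yl}-3-[(triisopropylsilyl)oxy]buta-1,3-dien-1-one | O=C=C(c1cc(C2OCCO2)ccc1OCc1ccccc1)/C(O[Si](C(C)C)(C(C)C)C(C)C)=C\c1cc(=O)cc(-c2ccc(OCc3ccccc3)cc2)o1 | intermediate (not isolated)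
18 | 6-[2-(benzyloxy)-5-(1,3-dioxolan-2-yl)phenyl]-2-[4-(benzyloxy)phenyl]-5-hydroxy-7-[(triisopropylsilyl)oxy]-4H-chromen-4-one | CC(C)[Si](Oc1cc2oc(-c3ccc(OCc4ccccc4)cc3)cc(=O)c2c(O)c1-c1cc(C2OCCO2)ccc1OCc1ccccc1)(C(C)C)C(C)C | intermediate
19 | 4-(benzyloxy)-3-{2-[4-(benzyloxy)phenyl]-5-hydroxy-4-oxo-7-[(triisopropylsilyl)oxy]-4H-chromen-6-yl}benzaldehyde | CC(C)[Si](Oc1cc2oc(-c3ccc(OCc4ccccc4)cc3)cc(=O)c2c(O)c1-c1cc(C=O)ccc1OCc1ccccc1)(C(C)C)C(C)C | intermediate
20 | 1-(2,4,6-trihydroxyphenyl)ethanone | CC(=O)c1c(O)cc(O)cc1O | starting material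
21 | 1-[2,4-bis(benzyloxy)-6-hydroxyphenyl]ethanone | CC(=O)c1c(O)cc(OCc2ccccc2)cc1OCc1ccccc1 | intermediate
22 | tert-butyl 3-[2,4-bis(benzyloxy)-6-hydroxyphenyl]-3-oxopropanoate | CC(C)(C)OC(=O)CC(=O)c1c(O)cc(OCc2ccccc2)cc1OCc1ccccc1 | intermediate
23 | tert-butyl 2-[2,4-bis(benzyloxy)-6-hydroxybenzoyl]-3-(4-(benzyloxy)-3-{2-[4-(benzyloxy)phenyl]-5-hydroxy-4-oxo-7-[(triisopropylsilyl)oxy]-4H-chromen-6-yl}phenyl)prop-2-enoate (geometry not controlled) | CC(C)(C)OC(=O)C(=Cc1ccc(OCc2ccccc2)c(-c2c(O[Si](C(C)C)(C(C)C)C(C)C)cc3oc(-c4ccc(OCc5ccccc5)cc4)cc(=O)c3c2O)c1)C(=O)c1c(O)cc(OCc2ccccc2)cc1OCc1ccccc1 | intermediate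
24 | tert-butyl (2S,3R)-5,7-bis(benzyloxy)-2-(4-(benzyloxy)-3-{2-[4-(benzyloxy)phenyl]-5-hydroxy-4-oxo-7-[(triisopropylsilyl)oxy]-4H-chromen-6-yl}phenyl)-4-oxochromane-3-carboxylate | O=C1[C@H](C(=O)OC(C)(C)C)[C@@H](c2ccc(OCc3ccccc3)c(-c3c(O[Si](C(C)C)(C(C)C)C(C)C)cc4oc(-c5ccc(OCc6ccccc6)cc5)cc(=O)c4c3O)c2)Oc2cc(OCc3ccccc3)cc(OCc3ccccc3)c21 | intermediate (not isolated)
25 | (2S)-5,7-bis(benzyloxy)-2-(4-(benzyloxy)-3-{2-[4-(benzyloxy)phenyl]-5-hydroxy-4-oxo-7-[(triisopropylsilyl)oxy]-4H-chromen-6-yl}phenyl)-2,3-dihydro-4H-chromen-4-one | O=C1C[C@@H](c2ccc(OCc3ccccc3)c(-c3c(O[Si](C(C)C)(C(C)C)C(C)C)cc4oc(-c5ccc(OCc6ccccc6)cc5)cc(=O)c4c3O)c2)Oc2cc(OCc3ccccc3)cc(OCc3ccccc3)c21 | intermediate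
26 | (2S)-5,7-bis(benzyloxy)-2-(4-(benzyloxy)-3-{2-[4-(benzyloxy)phenyl]-5,7-dihydroxy-4-oxo-4H-chromen-6-yl}phenyl)-2,3-dihydro-4H-chromen-4-one | O=C1C[C@@H](c2ccc(OCc3ccccc3)c(-c3c(O)cc4oc(-c5ccc(OCc6ccccc6)cc5)cc(=O)c4c3O)c2)Oc2cc(OCc3ccccc3)cc(OCc3ccccc3)c21 | intermediate
27 | (2S)-2-{3-[5,7-dihydroxy-2-(4-hydroxyphenyl)-4-oxo-4H-chromen-6-yl]-4-hydroxyphenyl}-5,7-dihydroxy-2,3-dihydro-4H-chromen-4-one | O=C1C[C@@H](c2ccc(O)c(-c3c(O)cc4oc(-c5ccc(O)cc5)cc(=O)c4c3O)c2)Oc2cc(O)cc(O)c21 | target

## Step count and least certain steps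

Total: 15 steps. Longest linear sequence: 10 steps (1, 2, 3, 4, 8, 9, 12, 13, 14, 15, from compound 1). The side arms are steps 5–7 (to 14) and steps 10–11 (to 22).

**Step 8 (key step).**
- *What may go wrong:* the pyranone chromophore or the flavone product may absorb and rearrange. The ketene may dimerise or acylate the product phenol before it meets the alkyne. Compound 14 may undergo a thermal 1,3-silyl shift. The 6π closure onto pyranone C3, which is untested for this ring, may be slow and leave the cascade at the cyclobutenone stage.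
- *Fallback (ketene by dehydrochlorination in the dark):* from 8, a Wolff rearrangement catalysed by AgO2CPh in aqueous dioxane (Arndt–Eistert conditions) should give {6-[4-(benzyloxy)phenyl]-4-oxo-4H-pyran-2-yl}acetic acid F1. Oxalyl chloride with catalytic DMF converts it into {6-[4-(benzyloxy)phenyl]-4-oxo-4H-pyran-2-yl}acetyl chloride F2. Slow addition of Et3N to F2 and 14 in toluene at 80 °C generates 15 without light, and the same [2+2]/4π/6π sequence rejoins the route at 18.

**Step 3.**
- *What may go wrong:* the ketal may ionise before ring closure, so that the C3 enol oxygen closes onto C6 to a five-membered furanone instead of the 4-pyranone. Prolonged acid may also cleave the benzyl ether.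
- *Fallback (classical ester route):* from 2, Claisen condensation with diethyl oxalate (NaOEt, EtOH) gives ethyl 6-[4-(benzyloxy)phenyl]-2,4,6-trioxohexanoate F3. HCl in acetic acid closes it to ethyl 6-[4-(benzyloxy)phenyl]-4-oxo-4H-pyran-2-carboxylate F4. LiOH in aqueous THF at 0 °C gives 6-[4-(benzyloxy)phenyl]-4-oxo-4H-pyran-2-carboxylic acid F5. Oxalyl chloride gives 6-[4-(benzyloxy)phenyl]-4-oxo-4H-pyran-2-carbonyl chloride F6. (Trimethylsilyl)diazomethane, a non-explosive but toxic diazoalkane handled in a closed system, converts F6 into 8. This rejoins at 8, bypasses steps 3 and 4, and costs three more steps.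

**Step 7.**
- *What may go wrong:* excess alkyllithium may metalate the acetal C–H (fragmentation of the dioxolane) or the benzylic OCH2 (Wittig rearrangement). The carbenoid rearrangement may be incomplete.
- *Fallback (ynolate by acetylide oxidation):* from 11, LiAlH4 gives [2-(benzyloxy)-5-(1,3-dioxolan-2-yl)phenyl]methanol F7. MnO2 gives 2-(benzyloxy)-5-(1,3-dioxolan-2-yl)benzaldehyde F8. Ohira–Bestmann homologation (dimethyl (1-diazo-2-oxopropyl)phosphonate, K2CO3, MeOH) gives 2-[4-(benzyloxy)-3-ethynylphenyl]-1,3-dioxolane F9. Deprotonation with LiN(SiMe3)2, oxidation of the lithium acetylide with lithium tert-butyl peroxide to ynolate 13, and silylation with iPr3SiOSO2CF3 rejoin the route at 14.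

**Step 13.**
- *What may go wrong:* facial selectivity may be poor, because the doubly ortho-substituted aroyl group is twisted and the chelated 5''-OH may compete for the thiourea. Acid at 80 °C may partly racemise C2 by ionisation assisted by the para benzyloxy group.
- *Fallback (resolution instead of asymmetric catalysis):* from 23, closure with an achiral amine (DABCO, toluene, 25 °C) gives the racemic trans keto ester rac-24 F10, and p-TsOH at 80 °C gives the racemic flavanone rac-25 F11. Preparative chromatography on a chiral stationary phase delivers 25 and rejoins the route there. The (2R)-enantiomer of 25 F12 can be re-equilibrated with base through the chalcone and recycled.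

**Step 15.**
- *What may go wrong:* over-reduction (hydrogenolytic opening of the benzylic C2–O1 bond or saturation of C2''=C3''), or incomplete cleavage of the hindered 4'-O-benzyl group.
- *Fallback (non-reductive debenzylation):* from 26, BCl3 with pentamethylbenzene as cation scavenger in CH2Cl2 at −78 °C cleaves the four benzyl ethers by a Lewis acid path and gives 27 directly. No new compound is made (F0).

## Further compounds

F1 | step 8 | {6-[4-(benzyloxy)phenyl]-4-oxo-4H-pyran-2-yl}acetic acid | OC(=O)Cc1cc(=O)cc(-c2ccc(OCc3ccccc3)cc2)o1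
F2 | step 8 | {6-[4-(benzyloxy)phenyl]-4-oxo-4H-pyran-2-yl}acetyl chloride | ClC(=O)Cc1cc(=O)cc(-c2ccc(OCc3ccccc3)cc2)o1
F3 | step 3 | ethyl 6-[4-(benzyloxy)phenyl]-2,4,6-trioxohexanoate | CCOC(=O)C(=O)CC(=O)CC(=O)c1ccc(OCc2ccccc2)cc1
F4 | step 3 | ethyl 6-[4-(benzyloxy)phenyl]-4-oxo-4H-pyran-2-carboxylate | CCOC(=O)c1cc(=O)cc(-c2ccc(OCc3ccccc3)cc2)o1
F5 | step 3 | 6-[4-(benzyloxy)phenyl]-4-oxo-4H-pyran-2-carboxylic acid | OC(=O)c1cc(=O)cc(-c2ccc(OCc3ccccc3)cc2)o1
F6 | step 3 | 6-[4-(benzyloxy)phenyl]-4-oxo-4H-pyran-2-carbonyl chloride | ClC(=O)c1cc(=O)cc(-c2ccc(OCc3ccccc3)cc2)o1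
F7 | step 7 | [2-(benzyloxy)-5-(1,3-dioxolan-2-yl)phenyl]methanol | OCc1cc(C2OCCO2)ccc1OCc1ccccc1
F8 | step 7 | 2-(benzyloxy)-5-(1,3-dioxolan-2-yl)benzaldehyde | O=Cc1cc(C2OCCO2)ccc1OCc1ccccc1
F9 | step 7 | 2-[4-(benzyloxy)-3-ethynylphenyl]-1,3-dioxolane | C#Cc1cc(C2OCCO2)ccc1OCc1ccccc1
F10 | step 13 | racemic trans tert-butyl 5,7-bis(benzyloxy)-2-(4-(benzyloxy)-3-{2-[4-(benzyloxy)phenyl]-5-hydroxy-4-oxo-7-[(triisopropylsilyl)oxy]-4H-chromen-6-yl}phenyl)-4-oxochromane-3-carboxylate (rac-24) | O=C1C(C(=O)OC(C)(C)C)C(c2ccc(OCc3ccccc3)c(-c3c(O[Si](C(C)C)(C(C)C)C(C)C)cc4oc(-c5ccc(OCc6ccccc6)cc5)cc(=O)c4c3O)c2)Oc2cc(OCc3ccccc3)cc(OCc3ccccc3)c21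
F11 | step 13 | racemic 5,7-bis(benzyloxy)-2-(4-(benzyloxy)-3-{2-[4-(benzyloxy)phenyl]-5-hydroxy-4-oxo-7-[(triisopropylsilyl)oxy]-4H-chromen-6-yl}phenyl)-2,3-dihydro-4H-chromen-4-one (rac-25) | O=C1CC(c2ccc(OCc3ccccc3)c(-c3c(O[Si](C(C)C)(C(C)C)C(C)C)cc4oc(-c5ccc(OCc6ccccc6)cc5)cc(=O)c4c3O)c2)Oc2cc(OCc3ccccc3)cc(OCc3ccccc3)c21
F12 | step 13 | (2R)-enantiomer of 25 | O=C1C[C@H](c2ccc(OCc3ccccc3)c(-c3c(O[Si](C(C)C)(C(C)C)C(C)C)cc4oc(-c5ccc(OCc6ccccc6)cc5)cc(=O)c4c3O)c2)Oc2cc(OCc3ccccc3)cc(OCc3ccccc3)c21
F0 | step 15 | none | none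
A1 | alternative 1 | methyl 4-hydroxy-3-[5,7-bis(benzyloxy)-2-(4-benzyloxyphenyl)-4-oxochromen-6-yl]benzoate | COC(=O)c1ccc(O)c(-c2c(OCc3ccccc3)cc3oc(-c4ccc(OCc5ccccc5)cc4)cc(=O)c3c2OCc2ccccc2)c1
A2 | alternative 1 | 5,7-bis(benzyloxy)-2-(4-benzyloxyphenyl)-6-[2,2-bis(trimethylsilyloxy)ethenyl]chromen-4-one | C[Si](C)(C)OC(O[Si](C)(C)C)=Cc1c(OCc2ccccc2)cc2oc(-c3ccc(OCc4ccccc4)cc3)cc(=O)c2c1OCc1ccccc1
A3 | alternative 1 | [5,7-bis(benzyloxy)-2-(4-benzyloxyphenyl)-4-oxochromen-6-yl]acetic acid | OC(=O)Cc1c(OCc2ccccc2)cc2oc(-c3ccc(OCc4ccccc4)cc3)cc(=O)c2c1OCc1ccccc1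
A4 | alternative 1 | methyl 2-oxo-2H-pyran-5-carboxylate (methyl coumalate) | COC(=O)C1=COC(=O)C=C1
A5 | alternative 2 | tert-butyl (2S,3R)-5,7-bis(benzyloxy)-2-{4-(benzyloxy)-3-[5,7-bis(benzyloxy)-2-(4-benzyloxyphenyl)-4-oxochromen-6-yl]phenyl}-4-oxochromane-3-carboxylate | O=C1[C@H](C(=O)OC(C)(C)C)[C@@H](c2ccc(OCc3ccccc3)c(-c3c(OCc4ccccc4)cc4oc(-c5ccc(OCc6ccccc6)cc5)cc(=O)c4c3OCc3ccccc3)c2)Oc2cc(OCc3ccccc3)cc(OCc3ccccc3)c21
A6 | alternative 2 | tert-butyl 2-[2,4-bis(benzyloxy)-6-hydroxybenzoyl]-3-{4-(benzyloxy)-3-[5,7-bis(benzyloxy)-2-(4-benzyloxyphenyl)-4-oxochromen-6-yl]phenyl}prop-2-enoate | CC(C)(C)OC(=O)C(=Cc1ccc(OCc2ccccc2)c(-c2c(OCc3ccccc3)cc3oc(-c4ccc(OCc5ccccc5)cc4)cc(=O)c3c2OCc2ccccc2)c1)C(=O)c1c(O)cc(OCc2ccccc2)cc1OCc1ccccc1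
A7 | alternative 3 | (2S)-2-{4-(benzyloxy)-3-[5,7-bis(benzyloxy)-2-(4-benzyloxyphenyl)-4-oxochromen-6-yl]phenyl}-5,7-bis[(triisopropylsilyl)oxy]-2,3-dihydro-4H-chromen-4-one | O=C1C[C@@H](c2ccc(OCc3ccccc3)c(-c3c(OCc4ccccc4)cc4oc(-c5ccc(OCc6ccccc6)cc5)cc(=O)c4c3OCc3ccccc3)c2)Oc2cc(O[Si](C(C)C)(C(C)C)C(C)C)cc(O[Si](C(C)C)(C(C)C)C(C)C)c21
A8 | alternative 3 | 1-[2-({4-(benzyloxy)-3-[5,7-bis(benzyloxy)-2-(4-benzyloxyphenyl)-4-oxochromen-6-yl]phenyl}methoxy)-4,6-bis[(triisopropylsilyl)oxy]phenyl]-2-diazoethanone | [N-]=[N+]=CC(=O)c1c(OCc2ccc(OCc3ccccc3)c(-c3c(OCc4ccccc4)cc4oc(-c5ccc(OCc6ccccc6)cc5)cc(=O)c4c3OCc3ccccc3)c2)cc(O[Si](C(C)C)(C(C)C)C(C)C)cc1O[Si](C(C)C)(C(C)C)C(C)C
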